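The target is an all-trans 1-aryltetralin. Its ring B carbons C2 and C3 each lie next to a carboxyl-level carbon (the C2 methyl ester and the C3 hydroxymethyl group, a reduced acyl), and both hang from ring A through C1 and C4. The route therefore cuts the C2–C3 bond. The precursor is an open-chain compound in which ring A carries a methyl 3,3-diarylpropanoate arm (C1 already R) and a 3-arylpropanoyl (R)-4-benzyloxazolidinone arm. Double enolisation and one-electron oxidation with Fe(acac)3 join the two enolate carbons. In one operation this closes ring B, forms C2–C3 and sets C2 and C3, leaving the two carboxyls differentiated.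

Key step: step 6

Assumption: 4-benzyloxy-3-methoxybenzaldehyde (the benzyl ether of vanillin) is taken as a commercial starting material.

Assumption: step 5 needs aryl transfer to the Si face of Cβ of 11; the (1S,4S) antipode of the diene is written from the usual binding model (ester group turned away from the ligand phenyl) and not from a precedent on this substrate, so the sense would be checked on first use, both antipodes being available.

Step 1
Reactants: 1 4-benzyloxy-3-methoxybenzaldehyde
Product: 2 4-benzyloxy-2-bromo-5-methoxybenzaldehyde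
Conditions: Br2 (1.05 equiv), NaOAc, AcOH, rt
Reagents that add atoms: bromine, BrBr
Why: Electrophilic aromatic bromination is directed para to the methoxy group and ortho to the formyl group, the usual outcome for 3,4-dialkoxybenzaldehydes, and NaOAc buffers the HBr so that the benzyl ether is kept.

Step 2
Reactants: 2 4-benzyloxy-2-bromo-5-methoxybenzaldehyde; 3 Meldrum's acid (2,2-dimethyl-1,3-dioxane-4,6-dione)
Product: 6 3-(4-benzyloxy-2-bromo-5-methoxyphenyl)propanoic acid, via arylidene Meldrum's acid 4 (not isolated), via benzyl Meldrum's acid 5 (not isolated)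
Conditions: HCO2H–Et3N (5:2), 95 °C; then aq HCl
Reagents that add atoms: none
Why: Knoevenagel condensation gives the arylidene Meldrum's acid, formate transfers hydride to this strongly electrophilic alkene, and the 5-benzyl Meldrum's acid hydrolyses and decarboxylates on heating, so the two-carbon acid chain is installed in one pot without touching the aryl bromide or the benzyl ether (reductive Knoevenagel–decarboxylation in triethylammonium formate).

Step 3
Reactants: 6 3-(4-benzyloxy-2-bromo-5-methoxyphenyl)propanoic acid; 7 (R)-4-benzyloxazolidin-2-one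
Product: 9 (4R)-4-benzyl-3-[3-(4-benzyloxy-2-bromo-5-methoxyphenyl)propanoyl]oxazolidin-2-one, via mixed pivalic anhydride 8 (not isolated)
Conditions: PivCl, Et3N, THF, −20 °C; then LiCl, 7, rt
Reagents that add atoms: none
Why: The acid is activated as its mixed pivalic anhydride and the LiCl-activated oxazolidinone attacks the less hindered carbonyl (mixed-anhydride N-acylation of an oxazolidinone auxiliary), which needs no strong base and leaves the aryl bromide untouched.

Step 4
Reactants: 9 (4R)-4-benzyl-3-[3-(4-benzyloxy-2-bromo-5-methoxyphenyl)propanoyl]oxazolidin-2-one; 10 methyl acrylate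
Product: 11 methyl (E)-3-{5-benzyloxy-4-methoxy-2-[3-oxo-3-((4R)-4-benzyl-2-oxooxazolidin-3-yl)propyl]phenyl}acrylate
Conditions: Pd(OAc)2 (5 mol %), P(o-tol)3 (10 mol %), Et3N, DMF, 100 °C
Reagents that add atoms: none
Why: Mizoroki–Heck reaction, in which oxidative addition of the aryl bromide to zerovalent palladium, syn insertion of the acrylate and syn β-hydride elimination give the E cinnamate, while the imide and the benzyl ethers are inert to Et3N in DMF.

Step 5
Reactants: 11 methyl (E)-3-{5-benzyloxy-4-methoxy-2-[3-oxo-3-((4R)-4-benzyl-2-oxooxazolidin-3-yl)propyl]phenyl}acrylate; 12 4-benzyloxy-3-methoxyphenylboronic acid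
Product: 13 methyl (3R)-3-(4-benzyloxy-3-methoxyphenyl)-3-{5-benzyloxy-4-methoxy-2-[3-oxo-3-((4R)-4-benzyl-2-oxooxazolidin-3-yl)propyl]phenyl}propanoate
Conditions: Rh(acac)(C2H4)2 (5 mol %), (1S,4S)-2,5-diphenylbicyclo[2.2.2]octa-2,5-diene (5.5 mol %), K3PO4 (0.5 equiv), dioxane–H2O (10:1), 50 °C
Reagents that add atoms: none
Why: Hayashi–Miyaura asymmetric 1,4-addition, in which the aryl group passes from boron to the rhodium–diene complex, adds to Cβ of the enoate and the rhodium enolate is protonated by water; the chiral diene selects the Si face of Cβ so that the new stereocenter C1 should be R, and the weak base spares the imide.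

Step 6
Reactants: 13 methyl (3R)-3-(4-benzyloxy-3-methoxyphenyl)-3-{5-benzyloxy-4-methoxy-2-[3-oxo-3-((4R)-4-benzyl-2-oxooxazolidin-3-yl)propyl]phenyl}propanoate
Product: 15 methyl (1R,2S,3S)-7-benzyloxy-1-(4-benzyloxy-3-methoxyphenyl)-3-[(4R)-4-benzyl-2-oxooxazolidine-3-carbonyl]-6-methoxy-1,2,3,4-tetrahydronaphthalene-2-carboxylate, via dilithium dienolate 14 (not isolated)
Conditions: LiN(iPr)2 (2.2 equiv), THF (0.02 M), −78 °C; then Fe(acac)3 (2.2 equiv), THF, −78 °C to rt
Reagents that add atoms: none
Why: LiN(iPr)2 removes one proton alpha to the imide and one alpha to the ester to give dienolate 14; Fe(acac)3 takes one electron from the imide enolate, the resulting C3 radical adds to the ester enolate carbon C2, and a second equivalent of trivalent iron oxidises the ketyl-type radical anion to the ester, so that the C2–C3 bond forms. The closest known reactions are the oxidative heterocoupling of oxazolidinone imide enolates with ester enolates by Fe(acac)3 and the ring-closing oxidative coupling of dienolates. Ring B closes in a 6-exo-trig mode, C3 attacking C2 of the exocyclic enolate double bond (ring atoms C1, C2, C3, C4, C4a, C8a). C3 is controlled by the auxiliary: in the chelated Z imide enolate the benzyl group of the (R)-oxazolidinone covers one face, C2 bonds to the other and C3 becomes S; C2 is controlled by the ring, since a chair-like transition state with the C1 aryl, the ester and the acyl group all equatorial leads to the 1,2-trans-2,3-trans product (C2 S). The step needs ring closure to win over intermolecular coupling, which the short tether through ring A and the dilution secure, and it needs the auxiliary and the C1 stereocenter to favour the same diastereomer, which the pairing of the (R)-auxiliary with (R)-C1 should provide.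

Step 7
Reactants: 15 methyl (1R,2S,3S)-7-benzyloxy-1-(4-benzyloxy-3-methoxyphenyl)-3-[(4R)-4-benzyl-2-oxooxazolidine-3-carbonyl]-6-methoxy-1,2,3,4-tetrahydronaphthalene-2-carboxylate
Product: 17 methyl (1R,2S,3S)-7-benzyloxy-1-(4-benzyloxy-3-methoxyphenyl)-3-(hydroxymethyl)-6-methoxy-1,2,3,4-tetrahydronaphthalene-2-carboxylate, via C3 aldehyde 16 (not isolated)
Conditions: LiBH4 (1.2 equiv), MeOH (1.2 equiv), THF, 0 °C; pH 7 phosphate buffer
Reagents that add atoms: none
Why: The exocyclic imide carbonyl is far more electrophilic than the methyl ester, so hydride adds there first, the tetrahedral intermediate collapses to aldehyde 16 with loss of the auxiliary and the aldehyde is reduced at once (reductive cleavage of an N-acyloxazolidinone), while the low temperature and the buffered quench should keep the ester from reduction and from lactonisation, and no stereocenter is touched.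

Step 8
Reactants: 17 methyl (1R,2S,3S)-7-benzyloxy-1-(4-benzyloxy-3-methoxyphenyl)-3-(hydroxymethyl)-6-methoxy-1,2,3,4-tetrahydronaphthalene-2-carboxylate
Product: 18 methyl (1R,2S,3S)-7-hydroxy-1-(4-hydroxy-3-methoxyphenyl)-3-(hydroxymethyl)-6-methoxy-1,2,3,4-tetrahydronaphthalene-2-carboxylate
Conditions: H2 (1 atm), 10% Pd/C, EtOAc, rt
Reagents that add atoms: none
Why: Hydrogenolysis of the two aryl benzyl ethers over palladium on carbon in a neutral medium frees both phenols without affecting the methyl ester, the primary alcohol or the C1–H bond, and the absence of acid or base avoids lactonisation of the hydroxy ester.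

Compound list
1 | 4-benzyloxy-3-methoxybenzaldehyde | COc1cc(C=O)ccc1OCc1ccccc1 | starting material
2 | 4-benzyloxy-2-bromo-5-methoxybenzaldehyde | COc1cc(C=O)c(Br)cc1OCc1ccccc1 | intermediate
3 | Meldrum's acid (2,2-dimethyl-1,3-dioxane-4,6-dione) | CC1(C)OC(=O)CC(=O)O1 | starting material
4 | 5-(4-benzyloxy-2-bromo-5-methoxybenzylidene)-2,2-dimethyl-1,3-dioxane-4,6-dione | COc1cc(C=C2C(=O)OC(C)(C)OC2=O)c(Br)cc1OCc1ccccc1 | intermediate
5 | 5-(4-benzyloxy-2-bromo-5-methoxybenzyl)-2,2-dimethyl-1,3-dioxane-4,6-dione | COc1cc(CC2C(=O)OC(C)(C)OC2=O)c(Br)cc1OCc1ccccc1 | intermediate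
6 | 3-(4-benzyloxy-2-bromo-5-methoxyphenyl)propanoic acid | COc1cc(CCC(=O)O)c(Br)cc1OCc1ccccc1 | intermediate
7 | (R)-4-benzyloxazolidin-2-one | O=C1N[C@H](Cc2ccccc2)CO1 | starting material
8 | 3-(4-benzyloxy-2-bromo-5-methoxyphenyl)propanoic pivalic anhydride | COc1cc(CCC(=O)OC(=O)C(C)(C)C)c(Br)cc1OCc1ccccc1 | intermediate
9 | (4R)-4-benzyl-3-[3-(4-benzyloxy-2-bromo-5-methoxyphenyl)propanoyl]oxazolidin-2-one | COc1cc(CCC(=O)N2C(=O)OC[C@H]2Cc2ccccc2)c(Br)cc1OCc1ccccc1 | intermediate
10 | methyl acrylate | C=CC(=O)OC | starting material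
11 | methyl (E)-3-{5-benzyloxy-4-methoxy-2-[3-oxo-3-((4R)-4-benzyl-2-oxooxazolidin-3-yl)propyl]phenyl}acrylate | COC(=O)/C=C/c1cc(OCc2ccccc2)c(OC)cc1CCC(=O)N1C(=O)OC[C@H]1Cc1ccccc1 | intermediate
12 | 4-benzyloxy-3-methoxyphenylboronic acid | COc1cc(B(O)O)ccc1OCc1ccccc1 | starting material
13 | methyl (3R)-3-(4-benzyloxy-3-methoxyphenyl)-3-{5-benzyloxy-4-methoxy-2-[3-oxo-3-((4R)-4-benzyl-2-oxooxazolidin-3-yl)propyl]phenyl}propanoate | O=C(CCc1cc(OC)c(OCc2ccccc2)cc1[C@H](CC(=O)OC)c1ccc(OCc2ccccc2)c(OC)c1)N1C(=O)OC[C@H]1Cc1ccccc1 | intermediate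
14 | dilithium dienolate of 13 (Z imide enolate, ester enolate) | [Li+].[Li+].[O-]/C(=C\Cc1cc(OC)c(OCc2ccccc2)cc1[C@H](C=C([O-])OC)c1ccc(OCc2ccccc2)c(OC)c1)N1C(=O)OC[C@H]1Cc1ccccc1 | intermediate
15 | methyl (1R,2S,3S)-7-benzyloxy-1-(4-benzyloxy-3-methoxyphenyl)-3-[(4R)-4-benzyl-2-oxooxazolidine-3-carbonyl]-6-methoxy-1,2,3,4-tetrahydronaphthalene-2-carboxylate | COC(=O)[C@@H]1[C@@H](C(=O)N2C(=O)OC[C@H]2Cc2ccccc2)Cc2cc(OC)c(OCc3ccccc3)cc2[C@H]1c1ccc(OCc2ccccc2)c(OC)c1 | intermediate
16 | methyl (1R,2S,3S)-7-benzyloxy-1-(4-benzyloxy-3-methoxyphenyl)-3-formyl-6-methoxy-1,2,3,4-tetrahydronaphthalene-2-carboxylate | COC(=O)[C@@H]1[C@@H](C=O)Cc2cc(OC)c(OCc3ccccc3)cc2[C@H]1c1ccc(OCc2ccccc2)c(OC)c1 | intermediate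
17 | methyl (1R,2S,3S)-7-benzyloxy-1-(4-benzyloxy-3-methoxyphenyl)-3-(hydroxymethyl)-6-methoxy-1,2,3,4-tetrahydronaphthalene-2-carboxylate | COC(=O)[C@@H]1[C@@H](CO)Cc2cc(OC)c(OCc3ccccc3)cc2[C@H]1c1ccc(OCc2ccccc2)c(OC)c1 | intermediate
18 | methyl (1R,2S,3S)-7-hydroxy-1-(4-hydroxy-3-methoxyphenyl)-3-(hydroxymethyl)-6-methoxy-1,2,3,4-tetrahydronaphthalene-2-carboxylate | COC(=O)[C@@H]1[C@@H](CO)Cc2cc(OC)c(O)cc2[C@H]1c1ccc(O)c(OC)c1 | target

Total step count: 8. Longest linear sequence: 8 steps (1 to 18).

Steps most likely to fail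

Step 6. The ring closure may give incomplete control of the configuration at C2, because the face of the ester enolate is set only by the ring transition state, and intermolecular coupling may compete. Stereocontrol at C2 is then moved out of the bond-forming event. Setting out from 13, the coupling is run as in step 6. The crude tetralin, which would hold the C2 epimer methyl (1R,2R,3S)-7-benzyloxy-1-(4-benzyloxy-3-methoxyphenyl)-3-[(4R)-4-benzyl-2-oxooxazolidine-3-carbonyl]-6-methoxy-1,2,3,4-tetrahydronaphthalene-2-carboxylate F1, is equilibrated with DBU in toluene at rt. C1 cannot epimerise and the all-equatorial 1,2-trans-2,3-trans arrangement is the most stable, so deprotonation and reprotonation alpha to the ester should converge on 15, where the route is rejoined.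

Step 5. Insertion of the ortho-substituted, electron-rich cinnamate into the aryl–rhodium bond may be slow, which lets protodeboronation of 12 and base attack on the imide compete, and the level and sense of face selectivity at Cβ are not secured by a close precedent. The roles of the two partners are then reversed. Setting out from 9, Miyaura borylation (B2pin2, Pd(dppf)Cl2, KOAc, dioxane, 85 °C) gives the aryl pinacol boronate (4R)-4-benzyl-3-{3-[4-benzyloxy-5-methoxy-2-(4,4,5,5-tetramethyl-1,3,2-dioxaborolan-2-yl)phenyl]propanoyl}oxazolidin-2-one F2. Setting out from 1, Horner–Wadsworth–Emmons olefination with trimethyl phosphonoacetate (NaH, THF) gives the unhindered acceptor methyl (E)-3-(4-benzyloxy-3-methoxyphenyl)acrylate F3. Rh(acac)(C2H4)2 with the antipodal (1R,4R) diene then adds the ring A aryl group of F2 to the Re face of Cβ of F3, and the route is rejoined at 13.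

Step 7. Hydride may attack the methyl ester or the ring carbonyl of the auxiliary, and the C3 alkoxide may cyclise onto the C2 ester to give the trans-fused lactone. The imide is then cleaved and reduced in two separate operations that avoid an alkoxide. Setting out from 15, LiOH and H2O2 (THF–H2O, 0 °C) hydrolyse the imide selectively to (2S,3S,4R)-6-benzyloxy-4-(4-benzyloxy-3-methoxyphenyl)-7-methoxy-3-(methoxycarbonyl)-1,2,3,4-tetrahydronaphthalene-2-carboxylic acid F4 with release of 7. BH3·SMe2 (THF, 0 °C) then reduces the carboxylic acid in the presence of the methyl ester, and the route is rejoined at 17.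

Further compounds
F1 | step 6 | methyl (1R,2R,3S)-7-benzyloxy-1-(4-benzyloxy-3-methoxyphenyl)-3-[(4R)-4-benzyl-2-oxooxazolidine-3-carbonyl]-6-methoxy-1,2,3,4-tetrahydronaphthalene-2-carboxylate | COC(=O)[C@H]1[C@@H](C(=O)N2C(=O)OC[C@H]2Cc2ccccc2)Cc2cc(OC)c(OCc3ccccc3)cc2[C@H]1c1ccc(OCc2ccccc2)c(OC)c1
F2 | step 5 | (4R)-4-benzyl-3-{3-[4-benzyloxy-5-methoxy-2-(4,4,5,5-tetramethyl-1,3,2-dioxaborolan-2-yl)phenyl]propanoyl}oxazolidin-2-one | O=C(CCc1cc(OC)c(OCc2ccccc2)cc1B1OC(C)(C)C(C)(C)O1)N1C(=O)OC[C@H]1Cc1ccccc1
F3 | step 5 | methyl (E)-3-(4-benzyloxy-3-methoxyphenyl)acrylate | COC(=O)/C=C/c1ccc(OCc2ccccc2)c(OC)c1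
F4 | step 7 | (2S,3S,4R)-6-benzyloxy-4-(4-benzyloxy-3-methoxyphenyl)-7-methoxy-3-(methoxycarbonyl)-1,2,3,4-tetrahydronaphthalene-2-carboxylic acid | COC(=O)[C@@H]1[C@@H](C(=O)O)Cc2cc(OC)c(OCc3ccccc3)cc2[C@H]1c1ccc(OCc2ccccc2)c(OC)c1
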